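**Remark on the chemistry:** 1, 7 and 8 are taken as purchased. The 1,3-diketones 10 and 11 are written as their hydrogen-bonded enol tautomers, which stand for the tautomeric mixture.

## Analysis of the target

3-Methoxytangeretin (12) is a flavone: a 4H-chromen-4-one in which benzene ring A is fused along C4a–C8a to the γ-pyranone ring C, with a 4-methoxyphenyl ring B on C2. It has no stereocentre, so the problem is one of regiochemistry and crowding. Ring A is fully substituted: C5, C6, C7 and C8 carry methoxy groups, C8a carries the ring oxygen O1, and C4a carries the carbonyl carbon C4. C3 of ring C carries the sixth methoxy group. The sensitive points are the C5 methyl ether, which lies peri to the C4 carbonyl and is lost under Lewis or strong Brønsted acid, and the electron-rich ring A, which oxidises easily to a quinone once it bears a free phenol. The difficulty is that C4a is flanked on both sides by oxygen-bearing carbons (C5 and C8a), so classical acylation at C4a is hindered, and O1 must be told apart from four neighbouring methyl ethers. The strategy rests on C4: it is a lone carbonyl carbon bonded only to C4a of ring A and to the methoxy-bearing C3. It can therefore be delivered as carbon monoxide between an aryl iodide carbon (C4a) and an enolate carbon (C3), and all other atoms come from two simple aromatic building blocks.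

## Retrosynthetic reasoning

**12 to 11 (cut O1–C2).** The enol ether bond of ring C is the natural last bond. In the 2-hydroxyaryl 1,3-diketone 11 the C8a phenol can reach only the ring B carbonyl through a six-membered transition state, so the direction of closure is fixed. The cut removes ring C and exposes a 1,3-dicarbonyl unit with C4 in its middle. The forward step is an acid cyclodehydration that must be mild enough to spare the C5 methyl ether.

**11 to 10 (mask O1).** The phenol has to be hidden during the basic, palladium-catalysed step. A methoxymethyl acetal is chosen because it leaves under the same acid that closes ring C, so unmasking and cyclisation become one operation. A benzyl ether would mask equally well but would need a separate hydrogenolysis.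

**10 to 6, 7 and 8 (cut C4a–C4 and C3–C4).** Both bonds to C4 are cut, so C4 becomes carbon monoxide 8. This is preferred to cutting C4a–C4 alone, which would require acylating a ring carbon between two ortho oxygen substituents, and to cutting C2–C3, which still needs that hindered aryl ketone first. Ring A with all its oxygens then sits in aryl iodide 6, and ring B with C2, C3 and the C3 methoxy group sits in ketone 7. The forward reaction must make the carbonylative coupling faster than direct arylation of the enolate, and must acylate the enolate at carbon, not at oxygen.

**6 to 5 to 4 (O-protection, C–I bond).** Removing the acetal gives iodophenol 5, and removing iodine gives phenol 4. Phenol 4 has a single unsubstituted ring position, ortho to the hydroxyl, so the iodination cannot go elsewhere.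

**4 to 1 (C–O bond).** The hydroxyl of 4 is traced to a ring hydrogen of 1. The two ring hydrogens of 1 are equivalent and each is ortho to a methoxy group, so lithiation, borylation and oxidation in one flask should put the oxygen in place without any regiochemical choice.

## Alternatives that were turned down

**Alternative 1: biomimetic fold of an open chain into rings A and C.**
- Disconnection: C4a–C8a in ring A and O1–C2 in ring C, back to methyl 2,4,8,9-tetramethoxy-9-(4-methoxyphenyl)-3,5,7-trioxonon-8-enoate (A1), which holds every carbon from C2 to C8a.
- Forward key step: base would fold A1 by Claisen attack of the C4a methylene on the ester carbon. The cyclic triketone would aromatise to a phloroglucinol, and its C8a phenol would add to C2 and expel methoxide, giving 5,7-dihydroxy-3,6,8-trimethoxy-2-(4-methoxyphenyl)-4H-chromen-4-one (A2).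
- For it: two rings form in one metal-free operation, and the oxygen pattern of ring A is written into the chain. The phloroglucinol is symmetric, so either ortho phenol gives the same pyranone.
- Against it: A1 has three enolisable positions, two of them methoxy-substituted, so aldol folds and O-cyclisation to simple pyranones compete with the wanted Claisen closure. Building A1 needs a long series of enolate acylations through labile polycarbonyl intermediates. A2 still needs two O-methylations, one of them at the chelated C5 hydroxyl.
- Comparison: it is stronger in rings formed per step. The chosen route gives that up because ring A is bought complete as 1, its key step faces one chemoselectivity question instead of a network of enolate pathways, and it needs five steps in all.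

**Alternative 2: squarate ring expansion to ring A.**
- Disconnection: C8–C8a of ring A. Dimethyl squarate (A3) supplies C5 to C8 with their oxygens, and an alkenyllithium carrying the ester (C4 on C4a) and the benzyloxy group (on C8a) supplies the rest.
- Forward key step: addition to A3 gives methyl 3-(benzyloxy)-2-(1-hydroxy-2,3-dimethoxy-4-oxocyclobut-2-en-1-yl)prop-2-enoate (A4). Heating opens A4 to a dienylketene, which closes by a six-electron electrocyclisation and tautomerises to methyl 2-(benzyloxy)-3,6-dihydroxy-4,5-dimethoxybenzoate (A5).
- For it: every ring A substituent is placed without any aromatic substitution, the hexasubstituted ring forms from A4 under neutral thermal conditions, and C4 is already attached as the ester carbon.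
- Against it: the power to differentiate the ring A oxygens is wasted, because C5 to C8 all end as methoxy groups. A5 must be methylated twice to reach a pattern that 1 already has. The ester must then be joined to 7 by a Claisen condensation at a doubly ortho-substituted benzoate, which is the hindered acylation the chosen route avoids. The alkenyllithium that leads to A4 needs cryogenic handling and the sequence is roughly twice as long.
- Comparison: it is stronger in generality and would be the method of choice if the ring A oxygens had to differ. The chosen route offers a much shorter path and installs C4 without a hindered acylation.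

**Alternative 3: Dötz benzannulation of ring A onto a preformed pyranone.**
- Disconnection: C7–C8, C5–C6 and C4a–C5, back to pentacarbonyl{methoxy[5-methoxy-6-(4-methoxyphenyl)-4-oxo-4H-pyran-2-yl]methylidene}chromium (A6), di-tert-butoxyethyne (A7) and one carbonyl ligand.
- Forward key step: A7 inserts into the chromium–carbene bond, a carbonyl ligand inserts to give a vinylketene, and electrocyclisation with tautomerisation gives 6,7-di-tert-butoxy-5-hydroxy-3,8-dimethoxy-2-(4-methoxyphenyl)-4H-chromen-4-one (A8). The C5 hydroxyl comes from the carbonyl ligand and the C8 methoxy group from the carbene carbon.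
- For it: it is convergent and creates the fully substituted ring A in one step.
- Against it: chromium is used stoichiometrically. A6 requires metalation of a pyranone beside its ring oxygen in the presence of its own carbonyl group. The pyranone double bond that must take part in the electrocyclisation is an electron-poor vinylogous ester, so cyclobutenone and furan by-paths of the vinylketene are likely. A7 is thermally fragile. A8 needs two tert-butyl ether cleavages and three O-methylations, including the chelated C5 hydroxyl, and is prone to oxidation to a quinone.
- Comparison: it is stronger in convergence of ring construction. The chosen route uses catalytic palladium, carries all six methyl ethers from the start, and concentrates its risk in a single step.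

Key step: step 4

## Route

**Step 1**
Reactants: 1 1,2,3,4-tetramethoxybenzene
Product: 4 2,3,4,5-tetramethoxyphenol, via (2,3,4,5-tetramethoxyphenyl)lithium 2 (not isolated), via lithium aryl(trimethoxy)borate 3 (not isolated)
Conditions: n-BuLi, TMEDA, THF, 0 °C; B(OMe)3, −78 °C to rt; AcOH, 30% aq. H2O2, 0 °C to rt
Reagents that add atoms: hydrogen peroxide, OO
Why: Directed ortho-lithiation of 1 (both ring hydrogens are equivalent and each is ortho to a methoxy group), trapping with the borate ester and oxidative 1,2-shift of the aryl group from boron to oxygen (lithiation–borylation–oxidation) should give the phenol in one flask, with the new oxygen where O1 is needed.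

**Step 2**
Reactants: 4 2,3,4,5-tetramethoxyphenol
Product: 5 2-iodo-3,4,5,6-tetramethoxyphenol
Conditions: NIS, MeCN, 0 °C, dark
Reagents that add atoms: N-iodosuccinimide, O=C1CCC(=O)N1I
Why: Electrophilic aromatic iodination of a strongly activated phenol; the only unsubstituted ring carbon is ortho to the hydroxyl, so regiochemistry is fixed, and a mild iodine source at low temperature should limit oxidation of the ring.

**Step 3**
Reactants: 5 2-iodo-3,4,5,6-tetramethoxyphenol
Product: 6 1-iodo-2,3,4,5-tetramethoxy-6-(methoxymethoxy)benzene
Conditions: NaH, MOMCl, THF/DMF, 0 °C to rt
Reagents that add atoms: chloromethyl methyl ether, COCCl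
Why: Williamson-type O-alkylation of the sodium phenoxide with a small, reactive α-chloro ether, which tolerates the two ortho substituents; the acetal is inert to strong base and to palladium and leaves under the acid of step 5.

**Step 4**
Reactants: 6 1-iodo-2,3,4,5-tetramethoxy-6-(methoxymethoxy)benzene; 7 2-methoxy-1-(4-methoxyphenyl)ethanone; 8 carbon monoxide
Product: 10 (E)-3-hydroxy-2-methoxy-3-(4-methoxyphenyl)-1-[2,3,4,5-tetramethoxy-6-(methoxymethoxy)phenyl]prop-2-en-1-one (chelated enol form of the 1,3-diketone), via sodium enolate 9 (not isolated)
Conditions: 7 (2 equiv), NaN(SiMe3)2 (2.2 equiv), THF, 0 °C; then 6, Pd(dba)2 (5 mol%), Xantphos (5 mol%), CO (2 bar), THF, 80 °C; aq. NH4Cl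
Reagents that add atoms: none
Why: Zerovalent palladium ligated by Xantphos adds oxidatively to the C–I bond of 6, and the aryl group, pushed by its two ortho oxygen substituents, migrates to coordinated 8 to give an aroyl complex of divalent palladium, which forms the C4a–C4 bond. Sodium enolate 9 replaces iodide on palladium, and reductive elimination from the carbon-bound enolate forms the C3–C4 bond and returns zerovalent palladium. The closest known reaction is the palladium-catalysed carbonylative α-arylation of aryl alkyl ketones with aryl iodides, which gives 1,3-diketones under such conditions. The diketone is far more acidic than 7, so the second equivalent of base should convert it at once into its chelated sodium enolate, which shields it from retro-Claisen cleavage and pulls the sequence forward. No ring closes and no lasting stereocentre forms: the central carbon is sp2 in the enol and is stereogenic, but labile, only in the diketo tautomer. Carbonylative coupling must beat direct α-arylation; the doubly ortho-substituted aryl–palladium bond and the CO atmosphere favour this, because migration to CO relieves strain while enolate transfer to the crowded aryl complex is slow. C-acylation must beat O-acylation; reductive elimination from a carbon-bound palladium enolate provides this, and any enol ester that forms is itself an acyl donor towards excess 9 and should be funnelled to the same stabilised diketonate.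

**Step 5**
Reactants: 10 (E)-3-hydroxy-2-methoxy-3-(4-methoxyphenyl)-1-[2,3,4,5-tetramethoxy-6-(methoxymethoxy)phenyl]prop-2-en-1-one
Product: 12 3,5,6,7,8-pentamethoxy-2-(4-methoxyphenyl)-4H-chromen-4-one (3-methoxytangeretin), via free phenol diketone 11 (not isolated)
Conditions: HCl (1 M in MeOH), 55 °C
Reagents that add atoms: none
Why: Acid methanolysis of the methoxymethyl acetal frees the C8a phenol, which adds to the protonated ring B carbonyl (6-exo-trig, the only ring size possible) and loses water to give the aromatic pyranone; this is the cyclodehydration that ends a Baker–Venkataraman flavone synthesis, run briefly and at moderate temperature to spare the C5 methyl ether.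

## Compound list

1 | 1,2,3,4-tetramethoxybenzene | COc1ccc(OC)c(OC)c1OC | starting material
2 | (2,3,4,5-tetramethoxyphenyl)lithium | [Li]c1cc(OC)c(OC)c(OC)c1OC | intermediate (not isolated)
3 | lithium trimethoxy(2,3,4,5-tetramethoxyphenyl)borate | [Li+].CO[B-](OC)(OC)c1cc(OC)c(OC)c(OC)c1OC | intermediate (not isolated)
4 | 2,3,4,5-tetramethoxyphenol | COc1cc(O)c(OC)c(OC)c1OC | intermediate
5 | 2-iodo-3,4,5,6-tetramethoxyphenol | COc1c(I)c(O)c(OC)c(OC)c1OC | intermediate
6 | 1-iodo-2,3,4,5-tetramethoxy-6-(methoxymethoxy)benzene | COCOc1c(I)c(OC)c(OC)c(OC)c1OC | intermediate
7 | 2-methoxy-1-(4-methoxyphenyl)ethanone | COCC(=O)c1ccc(OC)cc1 | starting material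
8 | carbon monoxide | [C-]#[O+] | starting material
9 | sodium (Z)-2-methoxy-1-(4-methoxyphenyl)ethen-1-olate | [Na+].CO/C=C(\[O-])c1ccc(OC)cc1 | intermediate (not isolated)
10 | (E)-3-hydroxy-2-methoxy-3-(4-methoxyphenyl)-1-[2,3,4,5-tetramethoxy-6-(methoxymethoxy)phenyl]prop-2-en-1-one | COCOc1c(OC)c(OC)c(OC)c(OC)c1C(=O)/C(OC)=C(\O)c1ccc(OC)cc1 | intermediate
11 | (E)-3-hydroxy-1-(2-hydroxy-3,4,5,6-tetramethoxyphenyl)-2-methoxy-3-(4-methoxyphenyl)prop-2-en-1-one | COc1ccc(/C(O)=C(\OC)C(=O)c2c(O)c(OC)c(OC)c(OC)c2OC)cc1 | intermediate (not isolated)
12 | 3,5,6,7,8-pentamethoxy-2-(4-methoxyphenyl)-4H-chromen-4-one (3-methoxytangeretin) | COc1ccc(-c2oc3c(OC)c(OC)c(OC)c(OC)c3c(=O)c2OC)cc1 | target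

## Step count and risks

Total step count: 5. Longest linear sequence: 5 steps (1 to 4 to 5 to 6 to 10 to 12); 7 and 8 enter at step 4 as bought.

**Step 4 (key step).** Three things may go wrong.
- Oxidative addition to the electron-rich, doubly ortho-substituted C–I bond may be slow under CO, so that the catalyst is carbonylated and deposits as palladium black.
- The chelated, α-methoxy-substituted enolate 9 is a crowded secondary nucleophile, so coupling at carbon may lag behind O-acylation or behind reduction of the C–I bond.
- The ligand is a first choice and a narrower chelating bisphosphine may be needed.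

Fallback: from 4, a Baker–Venkataraman sequence returns to the route at 11.
- Ortho C-acylation of 4 with methoxyacetic acid in BF3·OEt2 (Fries-type, assisted by the hydroxyl) should give 1-(2-hydroxy-3,4,5,6-tetramethoxyphenyl)-2-methoxyethan-1-one F1.
- Esterification with 4-methoxybenzoyl chloride in pyridine should give 3,4,5,6-tetramethoxy-2-(2-methoxyacetyl)phenyl 4-methoxybenzoate F2.
- LiN(SiMe3)2 in THF should then shift the aroyl group from oxygen to the α-carbon to give 11, which is cyclised as in step 5.

**Step 1.** Lithiation may be incomplete, the electron-rich arylborate may lose boron by protonation before the aryl shift, or the product phenol may be oxidised further by excess peroxide.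

Fallback: from 1, returning at 4.
- Rieche formylation (Cl2CHOMe, TiCl4, CH2Cl2, 0 °C) should give 2,3,4,5-tetramethoxybenzaldehyde F3.
- This aldehyde has no free ortho or para hydroxyl, so alkaline Dakin conditions do not apply. A peracid Baeyer–Villiger oxidation (mCPBA, CH2Cl2) is used instead and should give 2,3,4,5-tetramethoxyphenyl formate F4.
- Methanolysis with K2CO3 in MeOH should give 4.

**Step 2.** The iodine electrophile may oxidise the para-methoxyphenol to a quinone (oxidative demethylation) instead of substituting the ring.

Fallback: from 4, returning at 6, with the order of protection and iodination reversed.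
- 4 is first converted with NaH and MOMCl into 1,2,3,4-tetramethoxy-5-(methoxymethoxy)benzene F5, which has no oxidisable phenol.
- Directed ortho-lithiation (n-BuLi, THF, 0 °C) at the only free ring position, between the acetal and a methoxy group, followed by I2, should give 6.

**Step 5.** Acetal cleavage needs more acid and time than the cyclodehydration. During that time the C5 methyl ether may be lost (assisted by chelation to the C4 carbonyl), or the diketone may be cleaved by acid methanolysis before the ring closes.

Fallback: from 5, returning at 11, with a benzyl ether so that unmasking is neutral.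
- Benzylation of 5 (BnBr, K2CO3, DMF) should give 2-(benzyloxy)-1-iodo-3,4,5,6-tetramethoxybenzene F6.
- Carbonylative coupling with 7 and 8 as in step 4 should give (E)-1-[2-(benzyloxy)-3,4,5,6-tetramethoxyphenyl]-3-hydroxy-2-methoxy-3-(4-methoxyphenyl)prop-2-en-1-one F7.
- Hydrogenolysis (H2, 10% Pd/C, EtOAc) should give 11, which then needs only a catalytic amount of p-TsOH in toluene for the dehydration to 12.

## Further compounds

F1 | step 4 | 1-(2-hydroxy-3,4,5,6-tetramethoxyphenyl)-2-methoxyethan-1-one | COCC(=O)c1c(O)c(OC)c(OC)c(OC)c1OC
F2 | step 4 | 3,4,5,6-tetramethoxy-2-(2-methoxyacetyl)phenyl 4-methoxybenzoate | COCC(=O)c1c(OC(=O)c2ccc(OC)cc2)c(OC)c(OC)c(OC)c1OC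
F3 | step 1 | 2,3,4,5-tetramethoxybenzaldehyde | COc1cc(C=O)c(OC)c(OC)c1OC
F4 | step 1 | 2,3,4,5-tetramethoxyphenyl formate | COc1cc(OC=O)c(OC)c(OC)c1OC
F5 | step 2 | 1,2,3,4-tetramethoxy-5-(methoxymethoxy)benzene | COCOc1cc(OC)c(OC)c(OC)c1OC
F6 | step 5 | 2-(benzyloxy)-1-iodo-3,4,5,6-tetramethoxybenzene | COc1c(OC)c(OC)c(OCc2ccccc2)c(I)c1OC
F7 | step 5 | (E)-1-[2-(benzyloxy)-3,4,5,6-tetramethoxyphenyl]-3-hydroxy-2-methoxy-3-(4-methoxyphenyl)prop-2-en-1-one | COc1ccc(/C(O)=C(\OC)C(=O)c2c(OCc3ccccc3)c(OC)c(OC)c(OC)c2OC)cc1
A1 | alternative 1 | methyl 2,4,8,9-tetramethoxy-9-(4-methoxyphenyl)-3,5,7-trioxonon-8-enoate (mixture of stereoisomers, all stereo elements lost in the fold) | COC(=O)C(OC)C(=O)C(OC)C(=O)CC(=O)C(OC)=C(OC)c1ccc(OC)cc1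
A2 | alternative 1 | 5,7-dihydroxy-3,6,8-trimethoxy-2-(4-methoxyphenyl)-4H-chromen-4-one | COc1ccc(-c2oc3c(OC)c(O)c(OC)c(O)c3c(=O)c2OC)cc1
A3 | alternative 2 | dimethyl squarate (3,4-dimethoxycyclobut-3-ene-1,2-dione) | COC1=C(OC)C(=O)C1=O
A4 | alternative 2 | methyl 3-(benzyloxy)-2-(1-hydroxy-2,3-dimethoxy-4-oxocyclobut-2-en-1-yl)prop-2-enoate (racemic, either alkene geometry) | COC(=O)C(=COCc1ccccc1)C1(O)C(OC)=C(OC)C1=O
A5 | alternative 2 | methyl 2-(benzyloxy)-3,6-dihydroxy-4,5-dimethoxybenzoate | COC(=O)c1c(OCc2ccccc2)c(O)c(OC)c(OC)c1O
A6 | alternative 3 | pentacarbonyl{methoxy[5-methoxy-6-(4-methoxyphenyl)-4-oxo-4H-pyran-2-yl]methylidene}chromium | COC(c1cc(=O)c(OC)c(-c2ccc(OC)cc2)o1)=[Cr](=C=O)(=C=O)(=C=O)(=C=O)=C=O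
A7 | alternative 3 | di-tert-butoxyethyne | CC(C)(C)OC#COC(C)(C)C
A8 | alternative 3 | 6,7-di-tert-butoxy-5-hydroxy-3,8-dimethoxy-2-(4-methoxyphenyl)-4H-chromen-4-one | COc1ccc(-c2oc3c(OC)c(OC(C)(C)C)c(OC(C)(C)C)c(O)c3c(=O)c2OC)cc1
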